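All runs stem from a simulated flask for an exercise; the scatter is artificial.

In ash the substrate and target readings sum to 99.9% at 8.00 h, and in both proposed steps the enzyme comes out as it went in. So we take the charge of enzyme as constant within a run, and each step's rate as carrying that enzyme as a factor. At the same substrate charge, a flask should then depend on enzyme concentration times time. We express this as the oak-equivalent time, τ, the time oak needs to give a flask's enzyme-time: τ = flask enzyme × flask time / oak enzyme. For theta this is 0.511 h.

| flask | substrate | enzyme | remark | time |
|---|---|---|---|---|
| ash | 0.072 M | 2.7 µM | run made earlier |  |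
| oak | 0.072 M | 47 µM | run made earlier |  |
| theta | 0.072 M | 2.0 µM |  | 12 h |
| beta | 0.072 M | 4.0 µM |  | 12 h |
| gamma | 0.072 M | 8.0 µM |  | 12 h |
| delta | 0.072 M | 15 µM |  | 12 h |
| eta | 0.072 M | 30 µM |  | 12 h |

| run | time / h | target / % | substrate / % |
|---|---|---|---|
| ash | 1.33 | 5.6 | 94.8 |
| ash | 3.00 | 12.6 | 87.2 |
| ash | 4.00 | 17.2 | 83.3 |
| ash | 6.00 | 26.9 | 72.4 |
| ash | 8.00 | 38.7 | 61.2 |
| oak | 0.667 | 66.4 | 32.9 |
| oak | 1.00 | 96.1 | 0 |
| oak | 2.00 | 89.4 | 0.2 |
| oak | 3.00 | 84.7 | 0.7 |
| oak | 5.00 | 75.7 | 0.3 |
| oak | 8.00 | 65.6 | 0.1 |

(each reading ± 0.5 percentage points)

- steps that have been proposed: target + enzyme <-> isomer of the product + enzyme; substrate + enzyme -> target + enzyme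
- "hardly changes" means that all values lie within two and a half points (for a concentration: within two and a half percent of the largest)

- amount of target at the end, in percent of the substrate charged for theta, beta, gamma, delta, eta, in this order
- the shape of the row from first to last (rises all the way / falls all the way / hardly changes / rises, then falls / falls, then rises)

The other flasks have τ of 1.02 h, 2.04 h, 3.83 h and 7.66 h. Each lies inside oak's readings, so we replace the curve between neighbouring readings by its mean slope. This gives target of 96.0% for beta, 89.2% for gamma, 81.0% for delta and 66.7% for eta. This assumes that the step from target to isomer, pseudo-first-order in target at fixed enzyme, follows the same clock.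

Theta is the weak link. In ash time it sits at 8.89 h, past the last ash reading. Continuing ash's last mean slope gives 43.9%. But ash gained 12 percentage points in its last interval, more than the 9.7 points of the equally long one before, so this slope reads low.

To reforge the link, we place ash's end at τ = 0.460 h and draw the chord to oak's first reading, which gives 45.5%. On a steepening curve this reads high. Theta stands a quarter of the way along that gap, so we stay near the lower figure and commit to 43.9%, which puts theta below beta and the later flasks falling.

The forecast reads 44%, 96%, 89%, 81% and 67%, rises, then falls, in the words “The target peaks near beta, then drains towards equilibrium”. The flasks give 43.6%, 96.3%, 89.7%, 80.4% and 67.2%, rises, then falls.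

    target + enzyme ⇌ isomer of the product + enzyme, rate k1*[enzyme]*[target] forward; the back reaction follows from the equilibrium constant (K = 1.00, k = 26.5 M⁻¹ min⁻¹)
    substrate + enzyme → target + enzyme, rate k2*[substrate]*[enzyme]/(1 + ([substrate]/Km2) + ([substrate]/Ksi2)^2) (0.0760 M, 7.94 mM, k = 20400 M⁻¹ min⁻¹)

Theta ended at 43.6% target with 55.7% substrate still in the flask; the forward step from target to isomer alone has a half-life of 9.1 d at theta's charged concentrations, longer than the 12 h run, and isomer stood at 0.751%. Beta at 6.00 h has τ = 0.511 h, theta's 0.511 h, and held 43.6% target against theta's 43.6%. Eta at 6.00 h has τ = 3.83 h, delta's 3.83 h, and held 80.4% target against delta's 80.4%.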